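The depside is cut at its ester bond into ring A acid 20 and ring B phenol 15. Ring B carries its carboxyl at C1, oxygens at C2, C3 and C4, and propyl at C6, which is the pattern of a folded C10 chain. In tert-butyl 4-(benzyloxy)-3,5,7-trioxodecanoate 10 the C3 and C5 ketones and the C4 benzyloxy group become these three ring oxygens. One base-mediated aldol from chain C2 to C7 (the ring B C1–C6 bond), with loss of water, closes and aromatizes ring B and delivers O3 already distinguished from the O2 and O4 phenols. Ring A comes from 5-propylresorcinol by formylation, protection and oxidation.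

Key step: step 6

Remark on the chemistry: the target is achiral. Compounds 9 and 10 carry one enolizable, racemic centre at chain C4, and 11 is a mixture of stereoisomers; all of these centres vanish on aromatization, so the SMILES are written without configuration. LiN(i-Pr)2 is taken as a commercial solution.

Step 1
Reactants: 1 benzyloxyacetyl chloride; 2 tert-butyl acetate
Product: 4 tert-butyl 4-(benzyloxy)-3-oxobutanoate, via lithium enolate of tert-butyl acetate 3 (not isolated)
Conditions: 2 (2.1 equiv), LiN(i-Pr)2 (2.1 equiv), THF, −78 °C; then 1 (1.0 equiv), −78 °C; AcOH quench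
Reagents that add atoms: none
Why: Crossed Claisen condensation in which the ester enolate is C-acylated by the acid chloride at low temperature, while the second equivalent of enolate deprotonates the more acidic β-keto ester as it forms and so should prevent double acylation.

Step 2
Reactants: 5 methyl 3-oxohexanoate
Product: 6 methyl 2-(2-propyl-1,3-dioxolan-2-yl)acetate
Conditions: ethylene glycol (1.5 equiv), p-TsOH·H2O (cat.), toluene, reflux, Dean–Stark
Reagents that add atoms: ethylene glycol, OCCO
Why: Acid-catalysed ketalization with azeotropic removal of water should mask the ketone as its 1,3-dioxolane, so that the C5–C10 unit can later act as an electrophile without an acidic methylene between two carbonyl groups.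

Step 3
Reactants: 6 methyl 2-(2-propyl-1,3-dioxolan-2-yl)acetate
Product: 7 N-methoxy-N-methyl-2-(2-propyl-1,3-dioxolan-2-yl)acetamide
Conditions: MeNH(OMe)·HCl (1.5 equiv), i-PrMgCl (3.0 equiv), THF, −20 → 0 °C; aq. NH4Cl
Reagents that add atoms: N,O-dimethylhydroxylamine hydrochloride, CNOC.Cl
Why: Weinreb amide synthesis by aminolysis of the methyl ester with the chloromagnesium amide made from the hydroxylamine salt and i-PrMgCl, which should add to the ester carbonyl at low temperature faster than it enolizes the ester or opens the ketal.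

Step 4
Reactants: 4 tert-butyl 4-(benzyloxy)-3-oxobutanoate; 7 N-methoxy-N-methyl-2-(2-propyl-1,3-dioxolan-2-yl)acetamide
Product: 9 tert-butyl 4-(benzyloxy)-3,5-dioxo-6-(2-propyl-1,3-dioxolan-2-yl)hexanoate, via dilithium dienediolate 8 (not isolated)
Conditions: 4 (1.3 equiv), LiN(i-Pr)2 (2.8 equiv), THF, −78 → −40 °C; then 7 (1.0 equiv), −78 → 0 °C; AcOH quench
Reagents that add atoms: none
Why: γ-Acylation of a β-keto ester dianion with a Weinreb amide (Claisen-type C-acylation), in which the second deprotonation takes place at C4, this terminus is the most nucleophilic carbon of 8, and the N-methoxy-N-methyl amide should hold the product at the ketone oxidation level until the quench.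

Step 5
Reactants: 9 tert-butyl 4-(benzyloxy)-3,5-dioxo-6-(2-propyl-1,3-dioxolan-2-yl)hexanoate
Product: 10 tert-butyl 4-(benzyloxy)-3,5,7-trioxodecanoate
Conditions: 1 M aq. HCl/THF (1:3), rt; extractive work-up, crude product used at once
Reagents that add atoms: water, O
Why: Acid-catalysed ketal hydrolysis in dilute aqueous acid at room temperature, conditions that a tert-butyl ester and a benzyl ether should survive and under which cyclodehydration of the freed triketone, which normally needs strong dehydrating acid, should stay slow.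

Step 6
Reactants: 10 tert-butyl 4-(benzyloxy)-3,5,7-trioxodecanoate
Product: 12 tert-butyl 3-(benzyloxy)-2,4-dihydroxy-6-propylbenzoate, via cyclic aldol adduct 11 (not isolated)
Conditions: aq. NaHCO3/Na2CO3 buffer (pH 9.2), THF, rt, argon; then citric acid to pH 4 on work-up
Reagents that add atoms: none
Why: At about pH 9 the chain equilibrates among its enolates; the one at the C2 methylene, flanked by the ester and the C3 ketone, adds to the C7 ketone to give cyclic aldol 11, and E1cB loss of water followed by enolization of the former C3 and C5 carbonyls gives the arene, with chain C4 and its benzyloxy group becoming ring B C3. The closest known reaction type is the biomimetic base-mediated aldol cyclization and aromatization of 3,5,7-triketo esters to orsellinate-type resorcylates. The single ring closes in a 6-(enolexo)-exo-trig mode and forms the ring B C1–C6 bond. No stereocenter survives, since the three sp3 centres of 11 are all flattened on aromatization. The step needs chemoselectivity for the C2-to-C7 aldol over Claisen closure of C6 onto the ester, over lactonization through an enol oxygen and over aldol closure of C8 onto C3; the tert-butyl ester is a poor acyl acceptor, C8 is activated by one carbonyl only, and the weakly basic aqueous buffer is too mild for Claisen chemistry. Argon is kept over the mixture because the product phenoxide is an oxygen-sensitive pyrogallol monoether.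

Step 7
Reactants: 12 tert-butyl 3-(benzyloxy)-2,4-dihydroxy-6-propylbenzoate
Product: 13 tert-butyl 3-(benzyloxy)-2-hydroxy-4-(methoxymethoxy)-6-propylbenzoate
Conditions: MOMCl (1.1 equiv), i-Pr2NEt (1.5 equiv), CH2Cl2, 0 °C
Reagents that add atoms: chloromethyl methyl ether, COCCl
Why: Williamson-type O-alkylation (MOM ether formation) is expected at the 4-hydroxyl only, because the 2-hydroxyl is hydrogen-bonded to the ester carbonyl and flanked by two substituents.

Step 8
Reactants: 13 tert-butyl 3-(benzyloxy)-2-hydroxy-4-(methoxymethoxy)-6-propylbenzoate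
Product: 14 tert-butyl 3-(benzyloxy)-2-methoxy-4-(methoxymethoxy)-6-propylbenzoate
Conditions: MeI (3 equiv), K2CO3 (3 equiv), DMF, 40 °C
Reagents that add atoms: iodomethane, CI
Why: Williamson O-methylation of the remaining chelated 2-hydroxyl with MeI and K2CO3 in a dipolar aprotic solvent, the standard way to alkylate a hydrogen-bonded salicylate phenol once the more reactive hydroxyl is capped.

Step 9
Reactants: 14 tert-butyl 3-(benzyloxy)-2-methoxy-4-(methoxymethoxy)-6-propylbenzoate
Product: 15 tert-butyl 3-hydroxy-2-methoxy-4-(methoxymethoxy)-6-propylbenzoate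
Conditions: H2 (1 atm), 10% Pd/C, EtOAc, rt
Reagents that add atoms: none
Why: Catalytic hydrogenolysis of the benzyl ether should free the 3-hydroxyl alone, since the MOM ether, the methyl ether and the tert-butyl ester are inert to H2 over Pd/C under neutral conditions.

Step 10
Reactants: 16 5-propylbenzene-1,3-diol
Product: 18 2,4-dihydroxy-6-propylbenzaldehyde, via aryl iminium chloride 17 (not isolated)
Conditions: POCl3 (1.2 equiv), DMF, 0 °C → rt; then H2O, 50 °C
Reagents that add atoms: N,N-dimethylformamide, CN(C)C=O; water, O
Why: Vilsmeier–Haack formylation, in which the chloroiminium ion attacks the ring carbon para to one hydroxyl and ortho to the other (the usual site for 5-alkylresorcinols, not the carbon between the two hydroxyls), and aqueous hydrolysis of 17 gives the aldehyde.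

Step 11
Reactants: 18 2,4-dihydroxy-6-propylbenzaldehyde
Product: 19 2,4-bis(methoxymethoxy)-6-propylbenzaldehyde
Conditions: MOMCl (3 equiv), i-Pr2NEt (4 equiv), CH2Cl2, 0 °C → reflux
Reagents that add atoms: chloromethyl methyl ether, COCCl
Why: Double Williamson-type O-alkylation with excess MOMCl, in which the free 4-hydroxyl reacts first and warming with excess reagent should also cap the hydrogen-bonded 2-hydroxyl.

Step 12
Reactants: 19 2,4-bis(methoxymethoxy)-6-propylbenzaldehyde
Product: 20 2,4-bis(methoxymethoxy)-6-propylbenzoic acid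
Conditions: NaClO2, NaH2PO4, 2-methyl-2-butene, t-BuOH/H2O, rt
Reagents that add atoms: sodium chlorite, [Na+].[O-]Cl=O
Why: Pinnick oxidation converts the aldehyde into the acid near pH 4, mild enough for the MOM ethers, and 2-methyl-2-butene removes hypochlorous acid before it can chlorinate the electron-rich ring.

Step 13
Reactants: 15 tert-butyl 3-hydroxy-2-methoxy-4-(methoxymethoxy)-6-propylbenzoate; 20 2,4-bis(methoxymethoxy)-6-propylbenzoic acid
Product: 21 tert-butyl 3-{[2,4-bis(methoxymethoxy)-6-propylbenzoyl]oxy}-2-methoxy-4-(methoxymethoxy)-6-propylbenzoate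
Conditions: DCC (1.5 equiv), DMAP (1.0 equiv), CH2Cl2, rt → 40 °C
Reagents that add atoms: none
Why: Steglich esterification, in which carbodiimide activation of 20 and acyl transfer through DMAP deliver the aroyl group to the only free hydroxyl of 15; carbodiimide coupling is an established way to aryl esters (depsides) between ortho-disubstituted partners and avoids the acid chloride, which is incompatible with an ortho MOM ether.

Step 14
Reactants: 21 tert-butyl 3-{[2,4-bis(methoxymethoxy)-6-propylbenzoyl]oxy}-2-methoxy-4-(methoxymethoxy)-6-propylbenzoate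
Product: 22 3-[(2,4-dihydroxy-6-propylbenzoyl)oxy]-4-hydroxy-2-methoxy-6-propylbenzoic acid
Conditions: TFA/CH2Cl2 (1:3), H2O (10 equiv), 0 °C → rt
Reagents that add atoms: none
Why: Global acidolysis, in which TFA cleaves the three MOM acetals (oxocarbenium ions trapped by water) and the tert-butyl ester (loss of isobutene), while the hindered aryl ester between rings A and B and the methyl ether should be stable to this acid at or below room temperature.

Compound list
1 | benzyloxyacetyl chloride | O=C(Cl)COCc1ccccc1 | starting material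
2 | tert-butyl acetate | CC(=O)OC(C)(C)C | starting material
3 | lithium 1-(tert-butoxy)ethen-1-olate (lithium enolate of 2, formed in the flask) | [Li+].[O-]C(=C)OC(C)(C)C | intermediate
4 | tert-butyl 4-(benzyloxy)-3-oxobutanoate | O=C(COCc1ccccc1)CC(=O)OC(C)(C)C | intermediate
5 | methyl 3-oxohexanoate | CCCC(=O)CC(=O)OC | starting material
6 | methyl 2-(2-propyl-1,3-dioxolan-2-yl)acetate | CCCC1(CC(=O)OC)OCCO1 | intermediate
7 | N-methoxy-N-methyl-2-(2-propyl-1,3-dioxolan-2-yl)acetamide | CCCC1(CC(=O)N(C)OC)OCCO1 | intermediate
8 | dilithium 4-(benzyloxy)-1-(tert-butoxy)buta-1,3-diene-1,3-bis(olate) (dianion of 4, formed in the flask) | [Li+].[Li+].[O-]C(=CC([O-])=COCc1ccccc1)OC(C)(C)C | intermediate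
9 | tert-butyl 4-(benzyloxy)-3,5-dioxo-6-(2-propyl-1,3-dioxolan-2-yl)hexanoate (racemic at C4, enolizable) | CCCC1(CC(=O)C(OCc2ccccc2)C(=O)CC(=O)OC(C)(C)C)OCCO1 | intermediate
10 | tert-butyl 4-(benzyloxy)-3,5,7-trioxodecanoate (racemic at C4, enolizable) | CCCC(=O)CC(=O)C(OCc1ccccc1)C(=O)CC(=O)OC(C)(C)C | intermediate
11 | tert-butyl 3-(benzyloxy)-6-hydroxy-2,4-dioxo-6-propylcyclohexane-1-carboxylate (mixture of stereoisomers, formed in the flask) | CCCC1(O)CC(=O)C(OCc2ccccc2)C(=O)C1C(=O)OC(C)(C)C | intermediate
12 | tert-butyl 3-(benzyloxy)-2,4-dihydroxy-6-propylbenzoate | CCCc1cc(O)c(OCc2ccccc2)c(O)c1C(=O)OC(C)(C)C | intermediate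
13 | tert-butyl 3-(benzyloxy)-2-hydroxy-4-(methoxymethoxy)-6-propylbenzoate | CCCc1cc(OCOC)c(OCc2ccccc2)c(O)c1C(=O)OC(C)(C)C | intermediate
14 | tert-butyl 3-(benzyloxy)-2-methoxy-4-(methoxymethoxy)-6-propylbenzoate | CCCc1cc(OCOC)c(OCc2ccccc2)c(OC)c1C(=O)OC(C)(C)C | intermediate
15 | tert-butyl 3-hydroxy-2-methoxy-4-(methoxymethoxy)-6-propylbenzoate | CCCc1cc(OCOC)c(O)c(OC)c1C(=O)OC(C)(C)C | intermediate
16 | 5-propylbenzene-1,3-diol | CCCc1cc(O)cc(O)c1 | starting material
17 | N-(2,4-dihydroxy-6-propylbenzylidene)-N-methylmethanaminium chloride (formed in the flask) | CCCc1cc(O)cc(O)c1C=[N+](C)C.[Cl-] | intermediate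
18 | 2,4-dihydroxy-6-propylbenzaldehyde | CCCc1cc(O)cc(O)c1C=O | intermediate
19 | 2,4-bis(methoxymethoxy)-6-propylbenzaldehyde | CCCc1cc(OCOC)cc(OCOC)c1C=O | intermediate
20 | 2,4-bis(methoxymethoxy)-6-propylbenzoic acid | CCCc1cc(OCOC)cc(OCOC)c1C(=O)O | intermediate
21 | tert-butyl 3-{[2,4-bis(methoxymethoxy)-6-propylbenzoyl]oxy}-2-methoxy-4-(methoxymethoxy)-6-propylbenzoate | CCCc1cc(OCOC)cc(OCOC)c1C(=O)Oc1c(OCOC)cc(CCC)c(C(=O)OC(C)(C)C)c1OC | intermediate
22 | 3-[(2,4-dihydroxy-6-propylbenzoyl)oxy]-4-hydroxy-2-methoxy-6-propylbenzoic acid (achiral) | CCCc1cc(O)cc(O)c1C(=O)Oc1c(O)cc(CCC)c(C(=O)O)c1OC | target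

Total step count: 14
Longest linear sequence: 10 steps (steps 2, 3, 4, 5, 6, 7, 8, 9, 13, 14, from methyl 3-oxohexanoate 5)

Steps most likely to fail

Step 6. The enolate manifold may leak into Claisen closure onto the ester, O-cyclization to pyranones or retro-Claisen scission of the α-benzyloxy 1,3-diketone, and the product phenoxide may be oxidized by air. The fallback builds ring B by a Michael–Dieckmann sequence followed by dehydrogenation, and no longer by folding the open triketone. It sets out from 4: with KOt-Bu in t-BuOH/THF the C2 carbanion of 4 adds to methyl (E)-hex-2-enoate to give the Michael adduct 1-tert-butyl 5-methyl 2-[(benzyloxy)acetyl]-3-propylpentanedioate F1. In the same flask the benzyloxy-bearing carbon of F1 closes onto the methyl ester to give tert-butyl 3-(benzyloxy)-2,4-dioxo-6-propylcyclohexane-1-carboxylate F2. Dehydrogenation of F2 with DDQ in dioxane should then give the arene, and the route is rejoined at 12.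

Step 5. Hydrolysis of a ketal next to the 1,3-diketone may be sluggish, and stronger acid may remove the tert-butyl group or drive cyclodehydration of the freed triketone. The fallback assembles the chain by two successive polyanion acylations, so no masked ketone has to be unveiled. It sets out from 4: dianion 8, made as in step 4, is acylated with N-methoxy-N-methylacetamide to give tert-butyl 4-(benzyloxy)-3,5-dioxohexanoate F3. F3 is converted with LiN(i-Pr)2 (3.3 equiv) in THF into trilithium 3-(benzyloxy)-6-(tert-butoxy)hexa-1,3,5-triene-2,4,6-tris(olate) F4. Acylation of F4 at its terminal methylene carbon with N-methoxy-N-methylbutanamide, followed by an AcOH quench, should give the triketo ester under basic conditions only, and the route is rejoined at 10.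

Step 13. Acyl transfer between two ortho,ortho-disubstituted partners may be slower than rearrangement of the activated acid to an N-acylurea. The fallback switches ring A to benzyl ethers so that an acid chloride can be used, and ends with a neutral hydrogenolysis. It sets out from 18:
- Benzylation of 18 (BnBr, K2CO3, DMF) gives 2,4-bis(benzyloxy)-6-propylbenzaldehyde F5.
- Pinnick oxidation of F5 gives 2,4-bis(benzyloxy)-6-propylbenzoic acid F6.
- Oxalyl chloride with catalytic DMF converts F6 into 2,4-bis(benzyloxy)-6-propylbenzoyl chloride F7.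
- F7 acylates phenol 15 (Et3N, DMAP, CH2Cl2) to give tert-butyl 3-{[2,4-bis(benzyloxy)-6-propylbenzoyl]oxy}-2-methoxy-4-(methoxymethoxy)-6-propylbenzoate F8.
- TFA/CH2Cl2 with a little water removes the MOM and tert-butyl groups of F8 to give 3-{[2,4-bis(benzyloxy)-6-propylbenzoyl]oxy}-4-hydroxy-2-methoxy-6-propylbenzoic acid F9.
- Hydrogenolysis of F9 (H2, Pd/C, EtOAc) should give the target, and the route is rejoined at 22.

Further compounds
F1 | step 6 | 1-tert-butyl 5-methyl 2-[(benzyloxy)acetyl]-3-propylpentanedioate (mixture of stereoisomers) | CCCC(CC(=O)OC)C(C(=O)COCc1ccccc1)C(=O)OC(C)(C)C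
F2 | step 6 | tert-butyl 3-(benzyloxy)-2,4-dioxo-6-propylcyclohexane-1-carboxylate (mixture of stereoisomers) | CCCC1CC(=O)C(OCc2ccccc2)C(=O)C1C(=O)OC(C)(C)C
F3 | step 5 | tert-butyl 4-(benzyloxy)-3,5-dioxohexanoate (racemic at C4) | CC(=O)C(OCc1ccccc1)C(=O)CC(=O)OC(C)(C)C
F4 | step 5 | trilithium 3-(benzyloxy)-6-(tert-butoxy)hexa-1,3,5-triene-2,4,6-tris(olate) | [Li+].[Li+].[Li+].C=C([O-])C(OCc1ccccc1)=C([O-])C=C([O-])OC(C)(C)C
F5 | step 13 | 2,4-bis(benzyloxy)-6-propylbenzaldehyde | CCCc1cc(OCc2ccccc2)cc(OCc2ccccc2)c1C=O
F6 | step 13 | 2,4-bis(benzyloxy)-6-propylbenzoic acid | CCCc1cc(OCc2ccccc2)cc(OCc2ccccc2)c1C(=O)O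
F7 | step 13 | 2,4-bis(benzyloxy)-6-propylbenzoyl chloride | CCCc1cc(OCc2ccccc2)cc(OCc2ccccc2)c1C(=O)Cl
F8 | step 13 | tert-butyl 3-{[2,4-bis(benzyloxy)-6-propylbenzoyl]oxy}-2-methoxy-4-(methoxymethoxy)-6-propylbenzoate | CCCc1cc(OCc2ccccc2)cc(OCc2ccccc2)c1C(=O)Oc1c(OCOC)cc(CCC)c(C(=O)OC(C)(C)C)c1OC
F9 | step 13 | 3-{[2,4-bis(benzyloxy)-6-propylbenzoyl]oxy}-4-hydroxy-2-methoxy-6-propylbenzoic acid | CCCc1cc(OCc2ccccc2)cc(OCc2ccccc2)c1C(=O)Oc1c(O)cc(CCC)c(C(=O)O)c1OC
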